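## Structural features

The target, C26H30O8, has no stereocentre, so the whole problem is regiochemistry and functional-group tolerance. It consists of two aromatic units: a 1H-isochromen-1-one (isocoumarin) with a pentyl chain at C3, a hydroxyl at C6 and an ether oxygen at C8, and a pentasubstituted benzoic acid (ring B: C1' CO2H, C2' OH, C3' H, C4' OH, C5' O-aryl, C6' pentyl). The units are joined by the diaryl ether C8–O–C5', which sits peri to the lactone carbonyl C1 on one side and between the C4' hydroxyl and the C6' pentyl group on the other. Both rings are electron-rich and C5' has two ortho substituents, so a late aryl–oxygen coupling (Ullmann or SNAr) is badly served on both partners. The fragile groups are the 2,4-dihydroxybenzoic acid (protodecarboxylation in hot or strong acid), the enol lactone (opened by hydroxide, alkoxide or amines) and the free resorcinol-type phenols (oxidation, C-alkylation). The real difficulty is the hindered C8–O–C5' bond together with the contiguous substitution C4'–C5'–C6'–C1' of ring B. The key step uses the fact that C2'–C3'–C4'–C5', with its 1,3-oxygen pattern and the oxygenated C5', is the chain of a 4-aryloxy-3-oxobutanoate, while C6' (pentyl) and C1' (carboxyl) are the two acetylenic carbons of an oct-2-ynoate, so ring B can be grown around an ether oxygen that is already in place.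

## Logic of the disconnections

18 from 17. The O–CH3 bond at O6 of the isocoumarin and the O–C(CH3)3 bond of the ring B carboxyl are cut. Both are protecting-group bonds chosen so that one Lewis acid removes them together, which keeps the acid and the 6-phenol masked through all basic, silylating and thermal steps. The forward step must cleave the ester and the unchelated aryl methyl ether without loss of CO2 and without touching the diaryl ether or the lactone.

17 from 12 and 14. C5'–C6' and C1'–C2' are cut, which dissolves ring B into a four-carbon oxygenated diene and a two-carbon acetylenic ester. The cut is made here because the ether oxygen at C5' then sits on an enol-ether carbon of an open chain instead of a crowded aromatic carbon. The gain is that a pentasubstituted arene and a hindered diaryl ether become a phenol O-alkyl chain plus a simple ynoate. The forward step must bond C5' to the pentyl-bearing alkyne carbon and aromatize through 15 and 16 by loss of methanol, not of the aryloxy group.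

14 from 13. The O–C(CH3)3 ester bond is cut. The tert-butyl group is wanted because it shields the ester carbonyl from the nucleophilic diene and falls in the last step. The forward esterification must avoid nucleophiles that add to the triple bond.

12 from 10, and 10 from 9. The two O–Si bonds are cut in turn, with 11 lying between 10 and 12. This reduces the sensitive diene to a stable β-keto ester. The forward steps must enolize the ketone first and then remove a γ-hydrogen next to the aryloxy group without attack on the lactone, and must place the aryloxy group on the outer side of the diene.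

9 from 7 and 8. The ether bond O–CH2 is cut. Here the congested C8–O–C5' linkage is made as an SN2 reaction at a primary carbon. The forward step must make a chelated, weakly nucleophilic phenoxide react faster than 8 condenses with itself.

7 from 6. The O–CH3 bond at O8 is cut. Only this methyl ether can chelate a Lewis acid together with the lactone carbonyl, so one reagent distinguishes the two ethers. The forward step must stop after one cleavage.

6 from 5. The lactone bond O2–C1 is cut. This opens the heterocycle to a benzyl ketone with an ortho ester. The forward step must close through the enol oxygen and not through the carbon of the other enolate.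

5 from 2 and 3. The C3–C4 bond is cut, between the benzylic carbon and the acyl carbon. The isocoumarin side chain then comes from an acid chloride and the ortho-methyl group of a toluate, through 4. The forward step must stop at mono-acylation.

2 from 1. Two O–CH3 bonds are cut. The free phenols would quench the benzylic anion, so both are capped in one operation, which the chelated 2-hydroxyl makes slower but not difficult.

## Other disconnections considered

Alternative 1: The cut is at C4a–C4 and C8a–C1, the two carbon substituents of the isocoumarin benzo ring. In the forward sense the ortho-silyl aryl triflate A1 (methyl 4,6-dimethoxy-3-[5-methoxy-3-(trifluoromethanesulfonyloxy)-2-(trimethylsilyl)phenoxy]-2-pentylbenzoate) would release the aryne between C8a and C4a with fluoride. Dimethyl malonate A2 would insert, its carbanion bonding to C4a and one ester group migrating to C8a, to give the homophthalate A3 (methyl 3-[5-methoxy-2-(methoxycarbonyl)-3-(2-methoxy-2-oxoethyl)phenoxy]-4,6-dimethoxy-2-pentylbenzoate).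
- In its favour: the aryloxy group next to the aryne directs the nucleophile to the distal carbon C4a, so the regiochemistry is intrinsically well controlled, and both ortho carbons arrive in one step. On predictability of the bond-forming event this is the equal of the chosen plan or better.
- Against it: A1 already contains the hindered diaryl ether, so the hardest bond must still be made by coupling two electron-rich, ortho-substituted arenes. No ring is closed, and A3 needs acylation at C4 with a hexanoyl unit, cyclization and decarboxylation before the lactone exists. Four O-methyl groups and a hindered methyl benzoate remain, and their removal endangers the lactone or the acid.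
- Comparison: on structure the chosen plan solves the ether problem and Alternative 1 postpones it; on step economy Alternative 1 is clearly longer.

Alternative 2: The cut is at C4a–C8a and O2–C1, so both rings of the isocoumarin come from one open chain. In the forward sense the chain A4 (methyl 3-{[(2E,8E)-1,9-dimethoxy-1,5,7-trioxotetradeca-2,8-dien-3-yl]oxy}-4,6-dimethoxy-2-pentylbenzoate) would be deprotonated at C7 by a mild carbonate base. The dienolate carbon C8a would add to the C4a carbonyl and dehydrate to the benzo ring. Aqueous acid in the same flask would unmask the C3 ketone and close the lactone, giving A5 (methyl 3-[(6-hydroxy-1-oxo-3-pentyl-1H-isochromen-8-yl)oxy]-4,6-dimethoxy-2-pentylbenzoate).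
- In its favour: one flask forms one carbon–carbon bond, the benzo ring and the lactone. The ether oxygen is attached to an enol-ether carbon, as in the chosen plan. The 6-hydroxyl emerges free, which is better than the chosen plan because no demethylation is needed on that ring.
- Against it: A4 is a long, enolizable polycarbonyl chain that is hard to assemble and to store. The doubly activated C5 methylene is the most acidic site, and its attack on the C1 ester would give an acylphloroglucinol-type ring instead of the wanted aldol. Ring B must be made beforehand as a hindered phenol, and it still carries a methyl ester and two methyl ethers whose removal is harsher than the single last step of the chosen plan.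
- Comparison: the mechanistic idea is equally sound, but chemoselectivity among several cyclization modes is less secure than the polarity-matched cycloaddition, and the step count is higher.

Alternative 3: The cut is at C7–C8 and C4a–C8a, so the benzo ring of the future isocoumarin is made by cycloaddition on an ether oxygen that already carries ring B. In the forward sense the aryloxypropiolate A6 (methyl 4,6-dimethoxy-3-[(3-methoxy-3-oxoprop-1-yn-1-yl)oxy]-2-pentylbenzoate) and the diene A7 ((3Z)-2,4-bis(trimethylsilyloxy)penta-1,3-diene) would undergo a [4+2] cycloaddition. Loss of trimethylsilanol would then give A8 (methyl 3-[5-hydroxy-2-(methoxycarbonyl)-3-methylphenoxy]-4,6-dimethoxy-2-pentylbenzoate).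
- In its favour: it is the same reaction family as the chosen key step, so mechanistically its equal. A7 is simpler and sturdier than 12 and unsubstituted at its bonding terminus, which is better for the cycloaddition itself. A8 has a free 6-hydroxyl and the ortho-methyl benzoate needed for the lactone.
- Against it: A6 is an aryl ynol-ether ester of a doubly ortho-substituted phenol, a class that is difficult to prepare and to handle. Its oxygen donor on the β-carbon lowers its dienophilicity, and the new bond must form at that hindered, oxygen-bearing carbon. After the key step the isocoumarin still has to be built: phenol protection, lateral metalation in the presence of two methyl esters, acylation and lactonization. A global demethylation including a hindered methyl ester follows. Ring B must also be synthesized separately first.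
- Comparison: the chosen plan needs one step after its key step where this route needs about five, and it builds the simpler ring last on the more robust fragment.

Key step: step 9

Remarks on the chemistry:
- 15 forms as a racemate and both of its stereocentres vanish in the same flask.
- The aromatization is booked as loss of methanol from 15 followed by hydrolysis of two O–Si bonds, which in atoms equals loss of MeOSiMe3 and one silanol.
- 10 is drawn as the 2Z isomer although either geometry serves, because that double bond becomes the central single bond of 12.
- In 12 the 1Z,3Z descriptors place the aryloxy group on the outer side of the s-cis diene.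
- 2 is itself a catalogue compound, and buying it would remove step 1.

## Route

Step 1
Reactants: 1 methyl 2,4-dihydroxy-6-methylbenzoate (methyl orsellinate)
Product: 2 methyl 2,4-dimethoxy-6-methylbenzoate
Conditions: MeI (3 equiv), K2CO3 (3 equiv), acetone, reflux
Reagents that add atoms: iodomethane, CI
Why: Williamson O-methylation of both phenols; the hydrogen-bonded 2-hydroxyl reacts more slowly, hence excess reagent and heat, and the hindered methyl ester is not affected.

Step 2
Reactants: 2 methyl 2,4-dimethoxy-6-methylbenzoate; 3 hexanoyl chloride
Product: 5 methyl 2,4-dimethoxy-6-(2-oxoheptyl)benzoate, via benzylic lithium compound 4 (not isolated)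
Conditions: 2 (2.0 equiv), LiN(i-Pr)2 (2.0 equiv), THF, −78 °C; then 3 (1.0 equiv), −78 °C; aq. NH4Cl
Reagents that add atoms: none
Why: Lateral lithiation of the ortho-toluate, directed and stabilized by the ester, followed by C-acylation with the acid chloride; the second equivalent of anion deprotonates the more acidic benzyl ketone as it forms, which stops double acylation, and the excess 2 is recovered.

Step 3
Reactants: 5 methyl 2,4-dimethoxy-6-(2-oxoheptyl)benzoate
Product: 6 6,8-dimethoxy-3-pentyl-1H-isochromen-1-one
Conditions: p-TsOH·H2O (0.2 equiv), toluene, reflux, MeOH distilled off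
Reagents that add atoms: none
Why: Acid-catalysed enol lactonization (6-exo-trig attack of the conjugated enol oxygen on the protonated ester, then loss of methanol); acid is used so that the other enolate cannot C-acylate the ester to a naphthalenediol, as it could under base.

Step 4
Reactants: 6 6,8-dimethoxy-3-pentyl-1H-isochromen-1-one
Product: 7 8-hydroxy-6-methoxy-3-pentyl-1H-isochromen-1-one
Conditions: BCl3 (1.5 equiv), CH2Cl2, −78 to 0 °C; then H2O
Reagents that add atoms: none
Why: Chelation-controlled ether cleavage: boron bridges the lactone carbonyl and the peri 8-methoxy oxygen in a six-membered chelate and chloride removes only that methyl group, while the 6-methoxy group cannot chelate and survives at this temperature.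

Step 5
Reactants: 7 8-hydroxy-6-methoxy-3-pentyl-1H-isochromen-1-one; 8 methyl 4-chloro-3-oxobutanoate
Product: 9 methyl 4-[(6-methoxy-1-oxo-3-pentyl-1H-isochromen-8-yl)oxy]-3-oxobutanoate
Conditions: K2CO3 (3 equiv), 8 (2 equiv, added slowly), DMF, 50 °C; then 1 M HCl
Reagents that add atoms: none
Why: Williamson-type SN2 displacement of the α-keto primary chloride by the phenoxide, so the hindered ether oxygen is attached at an unhindered CH2; excess 8 offsets its base-induced self-condensation and carbonate is mild enough for the lactone.

Step 6
Reactants: 9 methyl 4-[(6-methoxy-1-oxo-3-pentyl-1H-isochromen-8-yl)oxy]-3-oxobutanoate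
Product: 10 methyl (2Z)-4-[(6-methoxy-1-oxo-3-pentyl-1H-isochromen-8-yl)oxy]-3-(trimethylsilyloxy)but-2-enoate
Conditions: Me3SiCl (1.8 equiv), Et3N (1.6 equiv), toluene, 20 °C, 48 h; filtered under Ar, used crude
Reagents that add atoms: chlorotrimethylsilane, C[Si](C)(C)Cl
Why: Amine-mediated O-silylation of the β-keto ester enol, the standard first stage in making 1,3-bis(silyloxy)dienes; the only enolizable carbonyl is the ketone, and the moisture-sensitive product is carried on without chromatography.

Step 7
Reactants: 10 methyl (2Z)-4-[(6-methoxy-1-oxo-3-pentyl-1H-isochromen-8-yl)oxy]-3-(trimethylsilyloxy)but-2-enoate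
Product: 12 8-{[(1Z,3Z)-4-methoxy-2,4-bis(trimethylsilyloxy)buta-1,3-dien-1-yl]oxy}-6-methoxy-3-pentyl-1H-isochromen-1-one, via lithium dienolate 11 (not isolated)
Conditions: LiN(i-Pr)2 (1.3 equiv), THF, −78 °C, 1 h; Me3SiCl (1.5 equiv), −78 to 20 °C; hexane, filtration under Ar, used crude
Reagents that add atoms: chlorotrimethylsilane, C[Si](C)(C)Cl
Why: Kinetic γ-deprotonation of the silyloxy enoate to the ester dienolate and O-silylation at the ester oxygen, the established second stage for this diene class; the hindered amide at −78 °C does not add to the lactone, and the aryloxy group is expected trans to the diene chain (Z), as the cycloaddition requires.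

Step 8
Reactants: 13 oct-2-ynoic acid
Product: 14 tert-butyl oct-2-ynoate
Conditions: t-BuOC(=NH)CCl3 (2 equiv), BF3·OEt2 (0.05 equiv), CH2Cl2/cyclohexane, 20 °C
Reagents that add atoms: tert-butyl 2,2,2-trichloroacetimidate, CC(C)(C)OC(=N)C(Cl)(Cl)Cl
Why: Acid-promoted O-tert-butylation of the carboxylic acid by the trichloroacetimidate, driven by formation of trichloroacetamide; no nucleophile is present that could add to the conjugated triple bond.

Step 9
Reactants: 12 8-{[(1Z,3Z)-4-methoxy-2,4-bis(trimethylsilyloxy)buta-1,3-dien-1-yl]oxy}-6-methoxy-3-pentyl-1H-isochromen-1-one; 14 tert-butyl oct-2-ynoate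
Product: 17 tert-butyl 4,6-dihydroxy-3-[(6-methoxy-1-oxo-3-pentyl-1H-isochromen-8-yl)oxy]-2-pentylbenzoate, via cyclohexa-1,4-diene cycloadduct 15 (not isolated), via bis(trimethylsilyl) aryl ether 16 (not isolated)
Conditions: 14 (4 equiv), neat, sealed tube, Ar, 120 °C; then 1 M HCl, THF, 20 °C
Reagents that add atoms: none
Why: The electron-rich diene 12 and the electron-poor ynoate 14 combine in a polar, asynchronous [4+2] cycloaddition in which the aryloxy-bearing terminus, the site of the largest HOMO coefficient, bonds to the β-carbon of 14 (C5'–C6') and the ketene-acetal carbon bonds to the α-carbon (C1'–C2'); a stepwise Mukaiyama–Michael addition followed by 6-exo-trig closure of the allenoate carbon onto the silyloxycarbenium ion would give the same connectivity. The closest known reaction type is the thermal benzannulation of 1-alkoxy-1,3-bis(silyloxy)buta-1,3-dienes with acetylenic esters, internal 3-alkyl ynoates included, to 6-substituted 2,4-dihydroxybenzoates. The one new ring, the benzoate ring, is closed by this intermolecular [4π+2π] event, suprafacial on both partners, to give the cyclohexa-1,4-diene 15. Its two sp3 centres (C2' and C5', with methoxy and aryloxy cis as follows from the 1Z,3Z diene) are transient and no stereocentre remains, so no stereocontrol is needed. Aromatization follows by 1,4-elimination of methanol (C5'–H with C2'–OMe) to 16, and dilute acid hydrolyses both silyl ethers to the resorcinol 17. The selectivity required is regiochemical; it rests on the matched polarization of the two partners and on the Z geometry of the aryloxy-bearing double bond, which keeps the aryloxy group outside the s-cis diene. The aryloxy group cannot be expelled during aromatization because C2' carries no hydrogen and C4' and C6' are sp2. The tert-butyl ester discourages attack of the diene at the ester carbonyl (pyranone formation) and tolerates 120 °C and the mild acidic work-up.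

Step 10
Reactants: 17 tert-butyl 4,6-dihydroxy-3-[(6-methoxy-1-oxo-3-pentyl-1H-isochromen-8-yl)oxy]-2-pentylbenzoate
Product: 18 4,6-dihydroxy-3-[(6-hydroxy-1-oxo-3-pentyl-1H-isochromen-8-yl)oxy]-2-pentylbenzoic acid
Conditions: BBr3 (8 equiv), CH2Cl2, −78 to 20 °C; then ice/H2O
Reagents that add atoms: none
Why: Lewis-acid dealkylation: the tert-butyl ester ionizes in the cold and the aryl methyl ether is cleaved by bromide attack on the O-methyl of its boron complex, while the diaryl ether and the lactone have no alkyl–oxygen bond that BBr3 can break; the salicylate unit is held as a boron chelate until the cold aqueous quench, which limits protodecarboxylation.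

## Compound list

1 | methyl 2,4-dihydroxy-6-methylbenzoate (methyl orsellinate) | COC(=O)c1c(C)cc(O)cc1O | starting material
2 | methyl 2,4-dimethoxy-6-methylbenzoate | COC(=O)c1c(C)cc(OC)cc1OC | intermediate
3 | hexanoyl chloride | CCCCCC(=O)Cl | starting material
4 | methyl 2-(lithiomethyl)-4,6-dimethoxybenzoate | [Li]Cc1cc(OC)cc(OC)c1C(=O)OC | intermediate (not isolated)
5 | methyl 2,4-dimethoxy-6-(2-oxoheptyl)benzoate | CCCCCC(=O)Cc1cc(OC)cc(OC)c1C(=O)OC | intermediate
6 | 6,8-dimethoxy-3-pentyl-1H-isochromen-1-one | CCCCCc1cc2cc(OC)cc(OC)c2c(=O)o1 | intermediate
7 | 8-hydroxy-6-methoxy-3-pentyl-1H-isochromen-1-one | CCCCCc1cc2cc(OC)cc(O)c2c(=O)o1 | intermediate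
8 | methyl 4-chloro-3-oxobutanoate (methyl 4-chloroacetoacetate) | COC(=O)CC(=O)CCl | starting material
9 | methyl 4-[(6-methoxy-1-oxo-3-pentyl-1H-isochromen-8-yl)oxy]-3-oxobutanoate | COC(=O)CC(=O)COc1cc(OC)cc2cc(CCCCC)oc(=O)c12 | intermediate
10 | methyl (2Z)-4-[(6-methoxy-1-oxo-3-pentyl-1H-isochromen-8-yl)oxy]-3-(trimethylsilyloxy)but-2-enoate | COC(=O)/C=C(\O[Si](C)(C)C)COc1cc(OC)cc2cc(CCCCC)oc(=O)c12 | intermediate
11 | lithium (1E,3Z)-1-methoxy-4-[(6-methoxy-1-oxo-3-pentyl-1H-isochromen-8-yl)oxy]-3-(trimethylsilyloxy)buta-1,3-dien-1-olate (same spatial arrangement as 12) | CO/C(O[Li])=C/C(/O[Si](C)(C)C)=C/Oc1cc(OC)cc2cc(CCCCC)oc(=O)c12 | intermediate (not isolated)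
12 | 8-{[(1Z,3Z)-4-methoxy-2,4-bis(trimethylsilyloxy)buta-1,3-dien-1-yl]oxy}-6-methoxy-3-pentyl-1H-isochromen-1-one | CO/C(O[Si](C)(C)C)=C/C(/O[Si](C)(C)C)=C/Oc1cc(OC)cc2cc(CCCCC)oc(=O)c12 | intermediate
13 | oct-2-ynoic acid | CCCCCC#CC(=O)O | starting material
14 | tert-butyl oct-2-ynoate | CCCCCC#CC(=O)OC(C)(C)C | intermediate
15 | tert-butyl 6-methoxy-3-[(6-methoxy-1-oxo-3-pentyl-1H-isochromen-8-yl)oxy]-2-pentyl-4,6-bis(trimethylsilyloxy)cyclohexa-1,4-diene-1-carboxylate (racemic, 3-aryloxy and 6-methoxy cis; one enantiomer drawn) | CCCCCC1=C(C(=O)OC(C)(C)C)[C@](OC)(O[Si](C)(C)C)C=C(O[Si](C)(C)C)[C@H]1Oc1cc(OC)cc2cc(CCCCC)oc(=O)c12 | intermediate (not isolated)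
16 | tert-butyl 3-[(6-methoxy-1-oxo-3-pentyl-1H-isochromen-8-yl)oxy]-2-pentyl-4,6-bis(trimethylsilyloxy)benzoate | CCCCCc1c(Oc2cc(OC)cc3cc(CCCCC)oc(=O)c23)c(O[Si](C)(C)C)cc(O[Si](C)(C)C)c1C(=O)OC(C)(C)C | intermediate (not isolated)
17 | tert-butyl 4,6-dihydroxy-3-[(6-methoxy-1-oxo-3-pentyl-1H-isochromen-8-yl)oxy]-2-pentylbenzoate | CCCCCc1c(Oc2cc(OC)cc3cc(CCCCC)oc(=O)c23)c(O)cc(O)c1C(=O)OC(C)(C)C | intermediate
18 | 4,6-dihydroxy-3-[(6-hydroxy-1-oxo-3-pentyl-1H-isochromen-8-yl)oxy]-2-pentylbenzoic acid | CCCCCc1cc2cc(O)cc(Oc3c(O)cc(O)c(C(=O)O)c3CCCCC)c2c(=O)o1 | target

## Step count and least certain steps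

Total: 10 steps. Longest linear sequence: 9 steps (steps 1 to 7, 9 and 10); step 8 is a one-step side branch.

Step 9 (key step). The cycloaddition onto a hindered internal ynoate may be slower than thermal decay of the diene (silyl migration, desilylation, polymerization), so conversion stalls; some bonding with reversed orientation is also conceivable. Fallback: starting from 12, the much more reactive dienophile oct-2-ynal (commercial) is used at 60 to 80 °C with the same acidic work-up. This should give 4,6-dihydroxy-3-[(6-methoxy-1-oxo-3-pentyl-1H-isochromen-8-yl)oxy]-2-pentylbenzaldehyde F1. A Pinnick-type chlorite oxidation (NaClO2, NaH2PO4, DMSO as hypochlorite scavenger, aqueous MeCN) would then give 4,6-dihydroxy-3-[(6-methoxy-1-oxo-3-pentyl-1H-isochromen-8-yl)oxy]-2-pentylbenzoic acid F2. BBr3 as in step 10 removes the remaining methyl ether and the route is rejoined at 18. The carboxyl oxidation level is thus set after ring formation, and 14 is not needed.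

Step 5. Base-induced self-condensation of 8, together with the low nucleophilicity of the chelated phenoxide, may consume the electrophile before O-alkylation is complete. Fallback: starting from 7, alkylation with methyl (2E)-4-bromo-3-methoxybut-2-enoate (K2CO3, acetone, reflux), an allylic bromide with no acidic methylene, should give methyl (2E)-3-methoxy-4-[(6-methoxy-1-oxo-3-pentyl-1H-isochromen-8-yl)oxy]but-2-enoate F3. Hydrolysis of the β-methoxy enoate with aqueous HCl in THF rejoins the route at 9.

Step 7. The lithium amide may attack or deprotonate elsewhere (addition to the lactone carbonyl, metalation next to the C3 side chain). Hydrolytic loss of silyl groups during isolation is a further risk. Fallback: starting from 9, double soft enolization with Me3SiOTf and Et3N in Et2O at 0 °C converts the β-keto ester into the bis(silyloxy)diene in one flask without any strong base. This bypasses 10 and rejoins the route at 12; no new compound is made.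

Step 10. Protodecarboxylation of the liberated 2,4-dihydroxybenzoic acid may occur during the slow cleavage of the unchelated 6-O-methyl ether, or that cleavage may stay incomplete. Fallback: the acid is released last under reductive, non-acidic conditions.
- Starting from 13, Steglich esterification with 2,2,2-trichloroethanol (N,N'-dicyclohexylcarbodiimide, cat. DMAP, CH2Cl2) gives 2,2,2-trichloroethyl oct-2-ynoate F4.
- Cycloaddition of F4 with 12 under the conditions of step 9 gives 2,2,2-trichloroethyl 4,6-dihydroxy-3-[(6-methoxy-1-oxo-3-pentyl-1H-isochromen-8-yl)oxy]-2-pentylbenzoate F5.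
- BBr3 cleaves only the methyl ether, because the electron-poor trichloroethyl ester neither ionizes nor undergoes SN2 cleavage, giving 2,2,2-trichloroethyl 4,6-dihydroxy-3-[(6-hydroxy-1-oxo-3-pentyl-1H-isochromen-8-yl)oxy]-2-pentylbenzoate F6.
- Zn dust in AcOH/THF at 20 °C fragments the ester and rejoins the route at 18.

Step 2. Proton transfer from the acid chloride (ketene formation), double acylation or self-condensation of the toluate anion may erode the acylation. Fallback: 3 is first converted with N,O-dimethylhydroxylamine hydrochloride and pyridine into N-methoxy-N-methylhexanamide F7. Its adduct with 4 is a chelated tetrahedral intermediate that persists until work-up, so only one equivalent of anion is needed and no ketone is exposed to base; aqueous acid releases the ketone and the route is rejoined at 5.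

## Further compounds

F1 | step 9 | 4,6-dihydroxy-3-[(6-methoxy-1-oxo-3-pentyl-1H-isochromen-8-yl)oxy]-2-pentylbenzaldehyde | CCCCCc1c(Oc2cc(OC)cc3cc(CCCCC)oc(=O)c23)c(O)cc(O)c1C=O
F2 | step 9 | 4,6-dihydroxy-3-[(6-methoxy-1-oxo-3-pentyl-1H-isochromen-8-yl)oxy]-2-pentylbenzoic acid | CCCCCc1c(Oc2cc(OC)cc3cc(CCCCC)oc(=O)c23)c(O)cc(O)c1C(=O)O
F3 | step 5 | methyl (2E)-3-methoxy-4-[(6-methoxy-1-oxo-3-pentyl-1H-isochromen-8-yl)oxy]but-2-enoate | COC(=O)/C=C(/OC)COc1cc(OC)cc2cc(CCCCC)oc(=O)c12
F0 | step 7 | none | none
F4 | step 10 | 2,2,2-trichloroethyl oct-2-ynoate | CCCCCC#CC(=O)OCC(Cl)(Cl)Cl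
F5 | step 10 | 2,2,2-trichloroethyl 4,6-dihydroxy-3-[(6-methoxy-1-oxo-3-pentyl-1H-isochromen-8-yl)oxy]-2-pentylbenzoate | CCCCCc1c(Oc2cc(OC)cc3cc(CCCCC)oc(=O)c23)c(O)cc(O)c1C(=O)OCC(Cl)(Cl)Cl
F6 | step 10 | 2,2,2-trichloroethyl 4,6-dihydroxy-3-[(6-hydroxy-1-oxo-3-pentyl-1H-isochromen-8-yl)oxy]-2-pentylbenzoate | CCCCCc1c(Oc2cc(O)cc3cc(CCCCC)oc(=O)c23)c(O)cc(O)c1C(=O)OCC(Cl)(Cl)Cl
F7 | step 2 | N-methoxy-N-methylhexanamide | CCCCCC(=O)N(C)OC
A1 | alternative 1 | methyl 4,6-dimethoxy-3-[5-methoxy-3-(trifluoromethanesulfonyloxy)-2-(trimethylsilyl)phenoxy]-2-pentylbenzoate | COC(=O)c1c(CCCCC)c(Oc2cc(OC)cc(OS(=O)(=O)C(F)(F)F)c2[Si](C)(C)C)c(OC)cc1OC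
A2 | alternative 1 | dimethyl malonate | COC(=O)CC(=O)OC
A3 | alternative 1 | methyl 3-[5-methoxy-2-(methoxycarbonyl)-3-(2-methoxy-2-oxoethyl)phenoxy]-4,6-dimethoxy-2-pentylbenzoate | COC(=O)Cc1cc(OC)cc(Oc2c(OC)cc(OC)c(C(=O)OC)c2CCCCC)c1C(=O)OC
A4 | alternative 2 | methyl 3-{[(2E,8E)-1,9-dimethoxy-1,5,7-trioxotetradeca-2,8-dien-3-yl]oxy}-4,6-dimethoxy-2-pentylbenzoate | COC(=O)/C=C(/Oc1c(OC)cc(OC)c(C(=O)OC)c1CCCCC)CC(=O)CC(=O)/C=C(/OC)CCCCC
A5 | alternative 2 | methyl 3-[(6-hydroxy-1-oxo-3-pentyl-1H-isochromen-8-yl)oxy]-4,6-dimethoxy-2-pentylbenzoate | CCCCCc1cc2cc(O)cc(Oc3c(OC)cc(OC)c(C(=O)OC)c3CCCCC)c2c(=O)o1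
A6 | alternative 3 | methyl 4,6-dimethoxy-3-[(3-methoxy-3-oxoprop-1-yn-1-yl)oxy]-2-pentylbenzoate | COC(=O)C#COc1c(OC)cc(OC)c(C(=O)OC)c1CCCCC
A7 | alternative 3 | (3Z)-2,4-bis(trimethylsilyloxy)penta-1,3-diene | C=C(O[Si](C)(C)C)/C=C(/C)O[Si](C)(C)C
A8 | alternative 3 | methyl 3-[5-hydroxy-2-(methoxycarbonyl)-3-methylphenoxy]-4,6-dimethoxy-2-pentylbenzoate | COC(=O)c1c(C)cc(O)cc1Oc1c(OC)cc(OC)c(C(=O)OC)c1CCCCC
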